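The numbers of this flask are made up; the flask was simulated.

In the early minutes, initiator and free monomer begin living ends, and each living end then adds free monomer to its chain, while transfer agent slowly kills the ends and an uncatalysed route takes some free monomer aside.

free monomer 1.0 M; transfer agent 0.100 M; initiator 76 mM; time 25 min

- average number of monomer units in a chain (chains begun, living or dead) at 25 min
- part of the free monomer that has reacted at 25 min

- the average divides the monomer in chains by the number of chains begun, living and dead together
- run time (flask): 25 min

    living end + transfer agent → dead chain (k1 = 1.5 L mol⁻¹ min⁻¹)
    free monomer + initiator → spent initiator (k2 = 0.0071 L mol⁻¹ min⁻¹)
    free monomer → uncatalysed product (k3 = 0.036 min⁻¹)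
    free monomer + initiator → living end + monomer in chains (k4 = 0.22 L mol⁻¹ min⁻¹)
    free monomer + living end → monomer in chains + living end, rate k5*[living end]*[free monomer] (k5 = 22 L mol⁻¹ min⁻¹)

Let the ends pile up undying: the half-life of free monomer is then 1.94 min, shorter than the 4.6 min half-life of a living end. Growth and starting both carry free monomer, so it cancels from their ratio. Replace the rising count of ends by its mean, half the final count. You then get the growth number, 658: growth constant times monomer charge over twice the starting constant times initiator charge. Its root is the chain length, 25.6, and the share of the initiator charge that begins chains is 51.3%.

Afterwards the ends fade with their mean lifetime, so free monomer meets a total exposure of 6.62, which gives 99.9%.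

Was one number enough? The uncatalysed route takes about 8.39% of the free monomer, and since the length goes as the root of the monomer that grows, that lowers it by about 4.29%; the thinning initiator raises it by about 16.0%, and the ends lost to transfer agent lower it by an amount I have not reckoned, so I hold the root as an estimate, with a margin no finer than these corrections.

The forecast says 26 (23 to 30) and 99.9% (99.5% to 100%), since “initiation stalls as the monomer runs out”.

The flask gives 26.1 and 99.9%.

Free monomer, the limiting reagent, ends at 0.12% of its charge, less than the 53% of initiator, so this flask used 47.0% of its initiator against 51.3% from the growth number. A neighbour flask charged with 0.40 M of free monomer has a growth number of 263, root 16.2; it reads 14.0, with 15.5% of its free monomer charge as uncatalysed product.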